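**Cold reading.** 78% of the starting material still stood after 3.00 min in the alder run, and with 22% of target the balance came to 100%. That target had used 7.33% of the partner, so I treated [partner] as steady, the pseudo-first-order view.

| setting | alder | south-east | north-west | north-east |
|---|---|---|---|---|
| starting material | 0.020 M | 0.020 M | 0.020 M | 0.020 M |
| partner | 3 equiv | 3.00 equiv | 3.00 equiv | 3.00 equiv |
| second substrate | 2.5 equiv | 5.00 equiv | 5.00 equiv | 5.00 equiv |
| temperature | −40 °C | −40 °C | −20 °C |  |
| remark | run made earlier |  |  | at −40 °C until 10 min, from then on at −20 °C |
| time |  | 15 min | 15 min | 15 min |

alder run (percent of the starting material charged)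

| time / min | target / % | starting material / % |
|---|---|---|
| 0.417 | 4 | 97 |
| 0.833 | 8 | 90 |
| 1.33 | 11 | 86 |
| 1.50 | 13 | 85 |
| 2.00 | 16 | 82 |
| 2.50 | 21 | 77 |
| 3.00 | 22 | 78 |

(each reading ± 1.5 percentage points)

- the earlier runs do not show what temperature does; that part of a forecast is a guess

- the best flask by amount of target, in percent of the starting material charged; "all alike" if 1.5 percentage points covers them all (south-east / north-west / north-east / all alike)
- amount of target at the end, in percent of the starting material charged, south-east
- amount of target at the end, in percent of the starting material charged, north-west
- amount of target at the end, in percent of the starting material charged, north-east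

**Two times.** The last alder reading gives a loss of 0.0828 /min. That makes a half-life of starting material at full partner, h, of 8.37 min. If the loss at −40 °C goes in step with [partner], h stretches as [partner] falls: divide it by the share of partner left. I held h against the run time of 15 min, which is 1.79 half-lives. With [partner] held steady and all the loss going to target, I reckoned 71.1% of target in south-east. The alder run has one amount of second substrate, so I left that out, and the warm flasks stayed a guess.

**The forecast.** It said 85% for south-east, above my figure, then 92% for north-west and 94% for north-east, with north-east best. On the warm flasks it added that “the target or selectivity may suffer in the warm”.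

**The result.** The best flask was south-east, with 29.9% against 2.97% in north-west and 12.1% in north-east.

    starting material + partner ⇌ target (K = 16.0 /M, k = 0.210 /M/s, Ea = 45.0 kJ/mol, ΔH = −6.00 kJ/mol)
    second substrate + partner → second product (k = 0.0950 /M/s, Ea = 54.0 kJ/mol)
    partner + target → over-reaction product (k = 0.0620 /M/s, Ea = 36.0 kJ/mol)
    second substrate ⇌ dormant form (K = 0.290, k = 0.0690 /s, Ea = 71.0 kJ/mol, ΔH = −15.0 kJ/mol)
    (constants at −20 °C)

**Not at rest.** In south-east 44.5% of the partner was left at 15.0 min, which by my rule put h at 18.8 min, longer than the run; 57.7% of the starting material stood there. In north-east, at the change of temperature at 10.0 min, 54.5% of the partner put h by the same rule at 15.4 min, with 59.9% of the starting material standing. South-east had not come to rest: by 150 min its partner stood at 2.33%, its starting material had risen to 71.6%, and its target had fallen to 2.42%.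

(The runs stem from a simulated flask with made-up constants; the scatter is artificial.)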